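**Plateau product.** If X stands still while J still reads 77%, the flask is sitting on a ceiling in [X][D] and is not short of substrate.

all flasks: temperature 40 °C
- epsilon: J 1.5 M; the very flask that is asked about, followed so far
- gamma: J 3 M; run made earlier
- flask: J 1.5 M; time 4.0 d

| run | time / h | X / % | J / % |
|---|---|---|---|
| epsilon | 15.0 | 12 | 84 |
| epsilon | 30.0 | 19 | 79 |
| epsilon | 50.0 | 19 | 75 |
| epsilon | 60.0 | 20 | 78 |
| epsilon | 72.0 | 20 | 78 |
| epsilon | 96.0 | 22 | 77 |
| gamma | 0.500 | 0 | 103 |
| gamma | 1.00 | 0 | 101 |
| gamma | 1.50 | 0 | 102 |
| gamma | 2.50 | 3 | 97 |
| gamma | 4.00 | 1 | 99 |
| gamma | 8.00 | 1 | 97 |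

(each reading ± 2 percentage points)

- south-west: at 4.0 d raise the temperature by 25 K, then wait 50 h
- north: change nothing and wait 50 h more
- west: at 4.0 d take out 90% of the D then present, then wait 50 h

- the volume of additions can be left aside
- at the start none of J is in solution
- the earlier runs do not show what temperature does; that part of a forecast is a guess
- a reading or a percentage of X counts all its forms, free or not

* X, in percent of the J first charged, at 4.0 d
* which option adds most X ("none" when 2 percentage points or less is all one gets) (south-west / north / west / none)
* X present, in percent of the J first charged, after north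
* X present, in percent of the J first charged, after west

**Reading it.** The epsilon readings from 50.0 h on average 20.2%, which this reckoning takes for now and for north. Taking D as formed mole for mole with X, and absent at the start, [X][D] reads 0.0923 M^2. This plateau product, [X][D] at standstill with solid J present, is an apparent equilibrium constant.

**West bracket.** West keeps [X] and cuts [D] to 10.0% of it, and each new X brings one new D, so the product must be rebuilt. From above: with D removed wholly, X would end at 32.8%. From below: [X] stays under that roof, so [D] must reach at least the plateau product divided by it, which puts X at 30.7%. The exact root multiplies X by 1.55, giving 31.3%. The epsilon readings reach the plateau by 30.0 h, less than the 50 h on offer.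

**The forecast.** It gives 21%, 22% after north, 32% after west and west as best, on the ground that “the plateau looks like an equilibrium or product inhibition”. Its west value lies inside the bracket.

**The flask.** X stands at 19.4%, stays at 19.4% after north, reaches 30.0% after west and loses 9.6 percentage points after south-west, so west is best. The west value lies under the bracket; the factor 1.55 on the flask's 19.4% gives 30.1%.

    E ⇌ X + D (K = 1.60 M, k = 0.0121 min⁻¹, Ea = 108 kJ mol⁻¹, ΔH = −48.0 kJ mol⁻¹)
    Q ⇌ X, rate k2*(cs2 - [X]) while solid is left; crystals form when [X] > cs2 (solubility = 0.490 M, k = 0.188 min⁻¹)
    J ⇌ E, rate k3*(cs3 - [E]) while solid is left; crystals form when [E] > cs3 (solubility = 0.0530 M, k = 0.0100 min⁻¹)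
    (constants at 40 °C)

**Hotter neighbour.** For a neighbour flask kept at 55 °C, amounts and time held, the heat of reaction scales the plateau product by 0.431, with the solubility of J held, to 0.0397 M^2. With [X] equal to [D], that puts X at 13.3%. The neighbour flask holds X at 12.7%, with D at 0.191 M after 96.0 h.

The data were generated by integration with made-up constants; scatter was added.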